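**Retrosynthetic overview**

- Pyronaamidine (20) is released last from its O-benzyl ether 19 by hydrogenolysis.
- The strategy rests on the 4-amino-1-methylimidazole-2,5-dione ring. Its N3'–C2'(=O)–N1'(CH3) segment lies between the amidine nitrogen and the acyl carbon C5', so it corresponds to methyl isocyanate. The ring is therefore closed from amidino ester 16 and MeNCO, forming N3'–C2' first and N1'–C5' second.
- 16 comes from 2-aminoimidazole 14 and ethyl 2-ethoxy-2-iminoacetate, which forms the exocyclic amidine C–N bond.
- 14 comes from 4,5-diiodo-1-methylimidazole: the C5 benzyl group by I/Mg exchange, aldehyde addition and ionic reduction; the C4 benzyl group by Negishi coupling; the C2 nitrogen by lithiation, azide transfer and reduction.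
- Ring order: the imidazole is bought; the imidazoledione is the only ring formed (step 9).

Key step: step 9

Remark: the target has no stereocentre (its SMILES carries no stereodescriptor), so no asymmetric step is needed and the carbinol of step 3 may be racemic. The dione ring is drawn as its 4-amino tautomer.

**Route**

Step 1
Reactants: 1 4,5-diiodo-1H-imidazole
Product: 2 4,5-diiodo-1-methyl-1H-imidazole
Conditions: NaH (1.1 equiv), DMF, 0 °C; MeI (1.05 equiv), 0 °C → rt
Reagents that add atoms: iodomethane, CI
Why: Deprotonation gives a symmetric diiodoimidazolide, so SN2 N-alkylation can give only one N-methyl isomer, and the electron-poor ring resists quaternisation.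

Step 2
Reactants: 3 2-hydroxy-3,4-dimethoxybenzaldehyde
Product: 4 2-(benzyloxy)-3,4-dimethoxybenzaldehyde
Conditions: BnBr, K2CO3, DMF, 60 °C
Reagents that add atoms: benzyl bromide, BrCc1ccccc1
Why: Williamson etherification of the phenoxide should proceed cleanly and masks the phenol against the organometallic, acidic and isocyanate steps that follow.

Step 3
Reactants: 2 4,5-diiodo-1-methyl-1H-imidazole; 4 2-(benzyloxy)-3,4-dimethoxybenzaldehyde
Product: 6 rac-[2-(benzyloxy)-3,4-dimethoxyphenyl](4-iodo-1-methyl-1H-imidazol-5-yl)methanol, via (4-iodo-1-methyl-1H-imidazol-5-yl)magnesium bromide 5 (not isolated)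
Conditions: EtMgBr (1.05 equiv), THF, 0 °C; then 4, 0 °C → rt; aq NH4Cl
Reagents that add atoms: none
Why: Iodine–magnesium exchange should occur selectively at C5, next to N1, where the carbanion is better stabilised, and the Grignard reagent then adds 1,2 to the aldehyde to give a racemic carbinol whose stereocentre is removed in step 4.

Step 4
Reactants: 6 rac-[2-(benzyloxy)-3,4-dimethoxyphenyl](4-iodo-1-methyl-1H-imidazol-5-yl)methanol
Product: 7 5-[2-(benzyloxy)-3,4-dimethoxybenzyl]-4-iodo-1-methyl-1H-imidazole
Conditions: Et3SiH (3 equiv), TFA (10 equiv), CH2Cl2, 0 °C → rt; aq NaHCO3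
Reagents that add atoms: none
Why: Ionic hydrogenation should work because the carbinol ionises to a benzylic cation stabilised by the para-methoxy and ortho-benzyloxy groups and is trapped by hydride from the silane, while the C–I bond and the benzyl aryl ether tolerate TFA at room temperature.

Step 5
Reactants: 7 5-[2-(benzyloxy)-3,4-dimethoxybenzyl]-4-iodo-1-methyl-1H-imidazole; 8 4-methoxybenzyl chloride
Product: 10 5-[2-(benzyloxy)-3,4-dimethoxybenzyl]-4-(4-methoxybenzyl)-1-methyl-1H-imidazole, via (4-methoxybenzyl)zinc chloride 9 (not isolated)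
Conditions: Zn dust, LiCl, THF, rt (8 → 9); then 7, Pd(OAc)2 (2 mol%), SPhos (4 mol%), THF, rt → 50 °C
Reagents that add atoms: none
Why: Negishi sp2–sp3 cross-coupling of the heteroaryl iodide with a benzylic zinc chloride, made by LiCl-mediated zinc insertion, installs the C4 benzyl group directly and so avoids a cation at the C4 benzylic carbon, which the neighbouring trialkoxyphenyl ring could trap in a six-membered Friedel–Crafts closure.

Step 6
Reactants: 10 5-[2-(benzyloxy)-3,4-dimethoxybenzyl]-4-(4-methoxybenzyl)-1-methyl-1H-imidazole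
Product: 13 2-azido-5-[2-(benzyloxy)-3,4-dimethoxybenzyl]-4-(4-methoxybenzyl)-1-methyl-1H-imidazole, via 2-lithioimidazole 11 (not isolated), via lithium imidazol-2-yl tosyltriazenide 12 (not isolated)
Conditions: n-BuLi (1.1 equiv), THF, −78 °C; TsN3 (1.2 equiv), −78 °C → rt; aq NH4Cl
Reagents that add atoms: tosyl azide (4-methylbenzenesulfonyl azide), Cc1ccc(cc1)S(=O)(=O)N=[N+]=[N-]
Why: Kinetic lithiation should occur at C2–H, the most acidic C–H and the only free ring position, and electrophilic azide transfer from tosyl azide then proceeds through a triazenide that expels sulfinate.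

Step 7
Reactants: 13 2-azido-5-[2-(benzyloxy)-3,4-dimethoxybenzyl]-4-(4-methoxybenzyl)-1-methyl-1H-imidazole
Product: 14 5-[2-(benzyloxy)-3,4-dimethoxybenzyl]-4-(4-methoxybenzyl)-1-methyl-1H-imidazol-2-amine
Conditions: H2 (1 atm), Lindlar catalyst, EtOH, rt
Reagents that add atoms: none
Why: Catalytic hydrogenation of the azide to the amine with loss of dinitrogen should be fast on lead-poisoned palladium, which does not hydrogenolyse the benzyl aryl ether.

Step 8
Reactants: 14 5-[2-(benzyloxy)-3,4-dimethoxybenzyl]-4-(4-methoxybenzyl)-1-methyl-1H-imidazol-2-amine; 15 ethyl 2-ethoxy-2-iminoacetate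
Product: 16 ethyl 2-amino-2-({5-[2-(benzyloxy)-3,4-dimethoxybenzyl]-4-(4-methoxybenzyl)-1-methyl-1H-imidazol-2-yl}imino)acetate
Conditions: 15 (1.5 equiv), abs. EtOH, rt → 40 °C, no acid
Reagents that add atoms: none
Why: In this Pinner-type amidine synthesis the exocyclic amine adds to the imidate carbon, which is the most electrophilic site of 15, and under neutral conditions the tetrahedral intermediate loses ethanol and not ammonia, leaving the ester for the key step.

Step 9
Reactants: 16 ethyl 2-amino-2-({5-[2-(benzyloxy)-3,4-dimethoxybenzyl]-4-(4-methoxybenzyl)-1-methyl-1H-imidazol-2-yl}imino)acetate; 17 methyl isocyanate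
Product: 19 O-benzyl pyronaamidine, 4-({5-[2-(benzyloxy)-3,4-dimethoxybenzyl]-4-(4-methoxybenzyl)-1-methyl-1H-imidazol-2-yl}amino)-1-methyl-1H-imidazole-2,5-dione, via N-(methylcarbamoyl)amidino ester 18 (not isolated)
Conditions: 17 (1.2 equiv), THF, 0 °C → rt; then Et3N (1 equiv), 50 °C; MeOH quench
Reagents that add atoms: none
Why: Proposed new method: the unsubstituted amidine nitrogen of 16, reacting through the tautomer in which it is the sp2 imino nitrogen, should add to the isocyanate carbon of 17 to give N-carbamoylamidine 18 (bond N3'–C2'), and the N-methylurea N–H of 18 should then attack the neighbouring oxalyl-type ethyl ester and expel ethanol (bond N1'–C5'). The closest known reaction type is the hydantoin synthesis from α-amino esters and isocyanates (urea formation, then acyl substitution), together with the known N-carbamoylation of amidines by isocyanates; what is new is their combination on an N-heteroaryl α-amidino ester. The one ring closed is the five-membered imidazole-2,5-dione, by a 5-exo-trig addition–elimination at the ester carbonyl. No stereocentre is formed. The step needs carbamoylation at the terminal amidine nitrogen and not at the imidazolyl-bearing nitrogen (which would lead to the isomeric 1-imidazolyl-5-iminohydantoin) or at ring N3; the terminal nitrogen is the least hindered, the other two are flanked by the N1-methyl and C4-benzyl groups and have their lone pairs delocalised into the imidazole, and carbamoylation at ring N3 is reversible. Because the N-methyl group arrives with 17 and the amidine carbon already carries the imidazolyl nitrogen, the position of the methyl group in the new ring is fixed by construction.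

Step 10
Reactants: 19 O-benzyl pyronaamidine
Product: 20 pyronaamidine, 4-{[5-(2-hydroxy-3,4-dimethoxybenzyl)-4-(4-methoxybenzyl)-1-methyl-1H-imidazol-2-yl]amino}-1-methyl-1H-imidazole-2,5-dione
Conditions: H2 (1 atm), 10% Pd/C, EtOAc–MeOH, rt
Reagents that add atoms: none
Why: Hydrogenolysis of the benzyl aryl ether should free the phenol, while the aryl methyl ethers and the conjugated acylamidine C=N are expected to be inert at 1 atm and room temperature.

**Compound list**

1 | 4,5-diiodo-1H-imidazole | Ic1nc[nH]c1I | starting material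
2 | 4,5-diiodo-1-methyl-1H-imidazole | Cn1cnc(I)c1I | intermediate
3 | 2-hydroxy-3,4-dimethoxybenzaldehyde | COc1ccc(C=O)c(O)c1OC | starting material
4 | 2-(benzyloxy)-3,4-dimethoxybenzaldehyde | COc1ccc(C=O)c(OCc2ccccc2)c1OC | intermediate
5 | (4-iodo-1-methyl-1H-imidazol-5-yl)magnesium bromide | Cn1cnc(I)c1[Mg]Br | intermediate
6 | rac-[2-(benzyloxy)-3,4-dimethoxyphenyl](4-iodo-1-methyl-1H-imidazol-5-yl)methanol (racemic) | COc1ccc(C(O)c2c(I)ncn2C)c(OCc2ccccc2)c1OC | intermediate
7 | 5-[2-(benzyloxy)-3,4-dimethoxybenzyl]-4-iodo-1-methyl-1H-imidazole | COc1ccc(Cc2c(I)ncn2C)c(OCc2ccccc2)c1OC | intermediate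
8 | 4-methoxybenzyl chloride | COc1ccc(CCl)cc1 | starting material
9 | (4-methoxybenzyl)zinc chloride | COc1ccc(C[Zn]Cl)cc1 | intermediate
10 | 5-[2-(benzyloxy)-3,4-dimethoxybenzyl]-4-(4-methoxybenzyl)-1-methyl-1H-imidazole | COc1ccc(Cc2ncn(C)c2Cc2ccc(OC)c(OC)c2OCc2ccccc2)cc1 | intermediate
11 | {5-[2-(benzyloxy)-3,4-dimethoxybenzyl]-4-(4-methoxybenzyl)-1-methyl-1H-imidazol-2-yl}lithium | [Li]c1nc(Cc2ccc(OC)cc2)c(Cc2ccc(OC)c(OC)c2OCc2ccccc2)n1C | intermediate
12 | lithium 3-{5-[2-(benzyloxy)-3,4-dimethoxybenzyl]-4-(4-methoxybenzyl)-1-methyl-1H-imidazol-2-yl}-1-tosyltriaz-2-en-1-ide | [Li+].Cc1ccc(cc1)S(=O)(=O)[N-]N=Nc1nc(Cc2ccc(OC)cc2)c(Cc2ccc(OC)c(OC)c2OCc2ccccc2)n1C | intermediate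
13 | 2-azido-5-[2-(benzyloxy)-3,4-dimethoxybenzyl]-4-(4-methoxybenzyl)-1-methyl-1H-imidazole | [N-]=[N+]=Nc1nc(Cc2ccc(OC)cc2)c(Cc2ccc(OC)c(OC)c2OCc2ccccc2)n1C | intermediate
14 | 5-[2-(benzyloxy)-3,4-dimethoxybenzyl]-4-(4-methoxybenzyl)-1-methyl-1H-imidazol-2-amine | Nc1nc(Cc2ccc(OC)cc2)c(Cc2ccc(OC)c(OC)c2OCc2ccccc2)n1C | intermediate
15 | ethyl 2-ethoxy-2-iminoacetate | CCOC(=N)C(=O)OCC | starting material
16 | ethyl 2-amino-2-({5-[2-(benzyloxy)-3,4-dimethoxybenzyl]-4-(4-methoxybenzyl)-1-methyl-1H-imidazol-2-yl}imino)acetate | CCOC(=O)C(N)=Nc1nc(Cc2ccc(OC)cc2)c(Cc2ccc(OC)c(OC)c2OCc2ccccc2)n1C | intermediate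
17 | methyl isocyanate | CN=C=O | starting material
18 | ethyl 2-({5-[2-(benzyloxy)-3,4-dimethoxybenzyl]-4-(4-methoxybenzyl)-1-methyl-1H-imidazol-2-yl}amino)-2-[(methylcarbamoyl)imino]acetate | CCOC(=O)C(=NC(=O)NC)Nc1nc(Cc2ccc(OC)cc2)c(Cc2ccc(OC)c(OC)c2OCc2ccccc2)n1C | intermediate
19 | O-benzyl pyronaamidine, 4-({5-[2-(benzyloxy)-3,4-dimethoxybenzyl]-4-(4-methoxybenzyl)-1-methyl-1H-imidazol-2-yl}amino)-1-methyl-1H-imidazole-2,5-dione | COc1ccc(Cc2nc(NC3=NC(=O)N(C)C3=O)n(C)c2Cc2ccc(OC)c(OC)c2OCc2ccccc2)cc1 | intermediate
20 | pyronaamidine | COc1ccc(Cc2nc(NC3=NC(=O)N(C)C3=O)n(C)c2Cc2ccc(OC)c(OC)c2O)cc1 | target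

**Step count and risks**

Total step count: 10. Longest linear sequence: 9 steps (steps 1 and 3–10 from compound 1; equally steps 2–10 from compound 3).

Steps most likely to fail:

1. Step 9 (proposed new method). Carbamoylation may take place at the imidazolyl-bearing amidine nitrogen or at ring N3 and lead to an isomeric ring or to acyclic ureas. Ring N3 may also close onto the ester before the urea does, and the isocyanate may oligomerise under base. The fallback uses known chemistry and brings the dione ring in preformed. It sets out from amine 14. Commercial 1-methylimidazolidine-2,4,5-trione is silylated with N,O-bis(trimethylsilyl)acetamide in MeCN to 1-methyl-4-[(trimethylsilyl)oxy]-1H-imidazole-2,5-dione F1. Amine 14 is added and the mixture is heated. Addition of the exocyclic amine to the silyl-activated C4 and loss of trimethylsilanol should give 19, where the route is rejoined before step 10.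

2. Step 8. Addition of the weakly nucleophilic, guanidine-like amine to the imidate may be slow. The tetrahedral intermediate may lose ammonia instead of ethanol, and on warming ring N3 may acylate itself with the ester of 16. The fallback inverts the order of the two C–N bond formations and sets out from 14, 15 and 17. Imidate 15 is first carbamoylated on nitrogen with 17 (THF, cat. Et3N, 0 °C) to ethyl 2-ethoxy-2-[(methylcarbamoyl)imino]acetate F2, an N-acylimidate far more electrophilic than 15. Amine 14 is then added in the same flask. Displacement of ethoxide should give the N-carbamoylamidine 18, which closes to 19 as in step 9.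

3. Step 5. Oxidative addition at the hindered C4–I bond, flanked by N3 and the C5 benzyl group, may be slow. Homocoupling of the benzylic zinc reagent and protodeiodination may then consume the partners. The fallback replaces the cross-coupling by carbonyl addition and deoxygenation and sets out from iodide 7. Iodine–magnesium exchange with EtMgBr (THF, rt) gives {5-[2-(benzyloxy)-3,4-dimethoxybenzyl]-1-methyl-1H-imidazol-4-yl}magnesium bromide F3. Addition to 4-methoxybenzaldehyde gives rac-{5-[2-(benzyloxy)-3,4-dimethoxybenzyl]-1-methyl-1H-imidazol-4-yl}(4-methoxyphenyl)methanol F4. Ionic hydrogenation with a large excess of Et3SiH and slow addition of TFA in CH2Cl2 at 0 °C, so that hydride transfer outruns Friedel–Crafts closure onto the neighbouring trialkoxyphenyl ring, should give 10.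

**Further compounds**

F1 | step 9 | 1-methyl-4-[(trimethylsilyl)oxy]-1H-imidazole-2,5-dione | CN1C(=O)N=C(O[Si](C)(C)C)C1=O
F2 | step 8 | ethyl 2-ethoxy-2-[(methylcarbamoyl)imino]acetate | CCOC(=O)C(OCC)=NC(=O)NC
F3 | step 5 | {5-[2-(benzyloxy)-3,4-dimethoxybenzyl]-1-methyl-1H-imidazol-4-yl}magnesium bromide | COc1ccc(Cc2c([Mg]Br)ncn2C)c(OCc2ccccc2)c1OC
F4 | step 5 | rac-{5-[2-(benzyloxy)-3,4-dimethoxybenzyl]-1-methyl-1H-imidazol-4-yl}(4-methoxyphenyl)methanol | COc1ccc(C(O)c2ncn(C)c2Cc2ccc(OC)c(OC)c2OCc2ccccc2)cc1
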